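**Plan**

- Retrosynthetic cuts, in this order: the five ester groups and the C11–C20 epoxide oxygen; the lactone bond C8–C17 (Reformatsky closure from an O7 2-bromopropanoate onto a C8 ketone); C6–Cl and C4–C5 with C2–C7 re-formed, which folds the ten-membered ring back into a trans-decalin; then C7–C6 (alkynyl addition) and C2–C3 (vinyl coupling).
- Enabling feature: the ten-membered ring C1–C10 carries oxygen on C2 and C7, plain CH2 at C3 and C4, the C16 methylene on C5 and chlorine on C6. This is what an anionic oxy-Cope shift leaves when a decalin (ring A C1/C14/C13/C12/C11/C10, ring B C1/C2/C7/C8/C9/C10) with vinyl and methoxy on C2 and propadienyl and hydroxyl on C7 opens across C2–C7 and the enolate is chlorinated.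
- Forward order: ring A is oxygenated first on the decalin (C13/C14 diol, C20 methylene, C12 alcohol), then ring B (C2 vinyl ether and C9 oxygen from one singlet-oxygen adduct, then C8 and C7). Ring B is then expanded to the ten-membered ring, the lactone is closed, and epoxidation and acylation finish the route.
- Stereochemistry: C1 comes from the starting enedione and C10 from dissolving-metal reduction. C13/C14 (OsO4), C2 (singlet oxygen) and C9 (hydride) are all set anti to the C15 methyl or its syn-axial reach. C6, C7 and C2 (final) come from reagent approach to the outer face of the ten-membered ring, C8/C17 from the tethered enolate, and C11 from hydroxyl-directed epoxidation.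

Key step: step 25

Assumption: the identifier is taken to mean exactly the stereoisomer of the given SMILES; briarane numbering is used for all intermediates (C2 and C7 are bonded in the decalins), and α/β mean the faces of H-10 and of the C15 methyl on C1 in the flat drawing.

**Route**

Step 1
Reactants: 1 (S)-8a-methyl-3,4,8,8a-tetrahydronaphthalene-1,6(2H,7H)-dione (Wieland–Miescher ketone)
Product: 2 2β-hydroxy enone
Conditions: NaBH4 (0.3 equiv), EtOH, −10 °C
Reagents that add atoms: none
Why: Chemoselective borohydride reduction of the saturated C2 ketone (the enone carbonyl is less electrophilic), with hydride entering anti to the angular methyl so that the C2 alcohol is β.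

Step 2
Reactants: 2 2β-hydroxy enone
Product: 3 2β-TBS ether
Conditions: TBSCl, imidazole, DMF, rt
Reagents that add atoms: tert-butyldimethylsilyl chloride CC(C)(C)[Si](C)(C)Cl
Why: Silyl ether formation masks O2 through the dissolving-metal step and the ring A work.

Step 3
Reactants: 3 2β-TBS ether
Product: 4 trans-decalin-12-one
Conditions: Li, NH3, THF, t-BuOH (1 equiv), −78 °C; then NH4Cl
Reagents that add atoms: none
Why: Dissolving-metal conjugate reduction of the enone, in which protonation of C10 on the α face gives the trans ring fusion (H-10 anti to the C15 methyl).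

Step 4
Reactants: 4 trans-decalin-12-one
Product: 5 13-en-12-one
Conditions: IBX, DMSO/fluorobenzene, 65 °C
Reagents that add atoms: none
Why: IBX dehydrogenation through the enol; a trans-fused ketone of this type enolises away from the ring fusion (toward C13), so the C13=C14 enone should form.

Step 5
Reactants: 5 13-en-12-one
Product: 6 13α,14α-diol
Conditions: OsO4 (cat.), N-methylmorpholine N-oxide, citric acid, t-BuOH/H2O, rt
Reagents that add atoms: osmium tetroxide (OsO4) O=[Os](=O)(=O)=O; N-methylmorpholine N-oxide C[N+]1([O-])CCOCC1; water O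
Why: Catalytic cis-dihydroxylation in which OsO4 adds to the face opposite the axial C15 methyl on the neighbouring C1, setting both new oxygens α.

Step 6
Reactants: 6 13α,14α-diol
Product: 7 13,14-acetonide
Conditions: Me2C(OMe)2, PPTS, CH2Cl2, rt
Reagents that add atoms: 2,2-dimethoxypropane COC(C)(C)OC
Why: Acid-catalysed acetal exchange on the cis-1,2-diol gives the five-membered isopropylidene acetal.

Step 7
Reactants: 7 13,14-acetonide
Product: 10 11(20)-methylene 12-ketone, via Mannich base 8 (not isolated), via trimethylammonium iodide 9 (not isolated)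
Conditions: LiN(iPr)2, THF, −78 °C; CH2=NMe2+ I−, −78 → 0 °C; then MeI, CH2Cl2/MeOH, rt; then NaHCO3 (aq), CH2Cl2
Reagents that add atoms: dimethylmethyleneiminium iodide C=[N+](C)C.[I-]
Why: Kinetic enolisation at the C11 methylene (not at the alkoxy-bearing C13 methine), Mannich reaction, quaternisation and E1cB loss of trimethylamine (Eschenmoser methylenation) install C20 as the exocyclic methylene.

Step 8
Reactants: 10 11(20)-methylene 12-ketone
Product: 11 12α-alcohol
Conditions: NaBH4, CeCl3·7H2O, MeOH, −78 °C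
Reagents that add atoms: none
Why: Luche 1,2-reduction in which the axial α trajectory at C12 is closed by the syn-axial C14 oxygen and the adjacent C13 oxygen, so hydride adds from the β face and the alcohol is α (all-cis with O13 and O14).

Step 9
Reactants: 11 12α-alcohol
Product: 12 12α-PMB ether
Conditions: NaH, PMBCl, Bu4NI (cat.), DMF, 0 °C → rt
Reagents that add atoms: 4-methoxybenzyl chloride COc1ccc(CCl)cc1
Why: Williamson etherification of the allylic alkoxide gives an ether that survives all later base, hydride and acid steps and is removed oxidatively at the end.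

Step 10
Reactants: 12 12α-PMB ether
Product: 13 2β-alcohol
Conditions: Bu4NF, THF, 50 °C
Reagents that add atoms: none
Why: Fluoride cleaves the only silyl ether present and leaves the acetonide and the PMB ether untouched.

Step 11
Reactants: 13 2β-alcohol
Product: 14 2-ketone
Conditions: Dess–Martin periodinane, NaHCO3, CH2Cl2, rt
Reagents that add atoms: none
Why: Dess–Martin oxidation of the hindered secondary alcohol under neutral conditions.

Step 12
Reactants: 14 2-ketone
Product: 15 7-en-2-one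
Conditions: LiN(iPr)2, THF, −78 °C; then PhS(Cl)=N-t-Bu, −78 °C
Reagents that add atoms: none
Why: One-flask enolate dehydrogenation with the sulfinimidoyl chloride (Mukaiyama type); the ketone can enolise only toward C7 because C1 is quaternary, and syn-elimination of the sulfenamide gives the C7=C8 enone.

Step 13
Reactants: 15 7-en-2-one
Product: 16 2-triflyloxy-2(7),8-diene
Conditions: KN(SiMe3)2, THF, −78 °C; then PhNTf2, −78 → 0 °C
Reagents that add atoms: N-phenylbis(trifluoromethanesulfonimide) O=S(=O)(N(c1ccccc1)S(=O)(=O)C(F)(F)F)C(F)(F)F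
Why: With no α′ hydrogen the amide base removes the γ hydrogen at C9, and O-sulfonylation of the linear dienolate gives the dienyl triflate.

Step 14
Reactants: 16 2-triflyloxy-2(7),8-diene; 17 tributyl(vinyl)stannane
Product: 18 2-vinyl-2(7),8-diene
Conditions: Pd(PPh3)4 (cat.), LiCl, THF, 60 °C
Reagents that add atoms: none
Why: Stille cross-coupling of an alkenyl triflate with a vinylstannane joins C2 to C3, with LiCl assisting transmetallation.

Step 15
Reactants: 18 2-vinyl-2(7),8-diene
Product: 20 2α-hydroxy-2β-vinyl-7-en-9-one, via endoperoxide 19 (not isolated)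
Conditions: O2, tetraphenylporphyrin (cat.), visible light, CH2Cl2, −78 °C; then Et3N (cat.), 0 °C
Reagents that add atoms: oxygen O=O
Why: Singlet-oxygen [4+2] cycloaddition to the s-cis ring diene from the α face (anti to the C15 methyl next to C2), then Kornblum–DeLaMare rearrangement, in which base removes the only peroxide α-hydrogen (H-9), gives the C9 ketone and the tertiary C2 alcohol with oxygen α and vinyl β; the base is kept catalytic and cold so that H-10 is left alone.

Step 16
Reactants: 20 2α-hydroxy-2β-vinyl-7-en-9-one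
Product: 21 2α-methyl ether
Conditions: MeOTf, 2,6-di-tert-butyl-4-methylpyridine, CH2Cl2, rt
Reagents that add atoms: methyl trifluoromethanesulfonate COS(=O)(=O)C(F)(F)F
Why: O-Methylation of the hindered tertiary alcohol with methyl triflate and a non-nucleophilic pyridine base avoids enolate formation at C10.

Step 17
Reactants: 21 2α-methyl ether
Product: 22 9β-alcohol
Conditions: NaBH4, CeCl3·7H2O, MeOH, −78 °C
Reagents that add atoms: none
Why: Luche 1,2-reduction in which the β face of C9 is screened by the syn-axial C15 methyl, so hydride adds from the α face and the alcohol is β (axial).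

Step 18
Reactants: 22 9β-alcohol
Product: 23 7β,8β-epoxide
Conditions: VO(acac)2 (cat.), t-BuOOH, CH2Cl2, 0 °C → rt
Reagents that add atoms: tert-butyl hydroperoxide CC(C)(C)OO
Why: Hydroxyl-directed epoxidation delivers oxygen to C7=C8 on the face of the C9 alcohol (β), while the vinyl and C11(20) alkenes have no free allylic hydroxyl and are left.

Step 19
Reactants: 23 7β,8β-epoxide
Product: 24 9β-PMB ether
Conditions: NaH, PMBCl, Bu4NI (cat.), DMF, 0 °C
Reagents that add atoms: 4-methoxybenzyl chloride COc1ccc(CCl)cc1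
Why: Williamson etherification; the cis epoxy alkoxide cannot reach the backside of C8, so no Payne rearrangement is expected.

Step 20
Reactants: 24 9β-PMB ether
Product: 25 7β,8α-diol
Conditions: KOH (aq), DMSO, 90 °C
Reagents that add atoms: water O
Why: SN2 opening of the epoxide by hydroxide in the trans-diaxial sense (Fürst–Plattner) at C8, the carbon remote from quaternary C2, gives the 8α-alcohol and leaves the 7β-alcohol; the acetonide is stable to base.

Step 21
Reactants: 25 7β,8α-diol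
Product: 26 8α-TES ether
Conditions: Et3SiCl, imidazole, CH2Cl2, −20 °C
Reagents that add atoms: chlorotriethylsilane CC[Si](Cl)(CC)CC
Why: Selective silylation of the more accessible C8 hydroxyl, the C7 hydroxyl being neopentyl and syn-axial to the C15 methyl and O9.

Step 22
Reactants: 26 8α-TES ether
Product: 27 7-ketone
Conditions: Dess–Martin periodinane, NaHCO3, CH2Cl2, rt
Reagents that add atoms: none
Why: Dess–Martin oxidation of the axial C7 alcohol under buffered conditions that do not epimerise C8.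

Step 23
Reactants: 27 7-ketone; 28 methyl propargyl ether
Product: 30 7α-(3-methoxyprop-1-ynyl) 7β-carbinol, via lithium alkynide 29 (not isolated)
Conditions: 28, n-BuLi, THF, −78 °C; CeCl3, −78 °C; then 27, −78 °C
Reagents that add atoms: none
Why: 1,2-Addition of an alkynylcerium reagent (low basicity suppresses enolisation toward C8); the axial β trajectory at C7 is closed by the syn-axial C15 methyl and O9, so the alkynyl group should enter equatorially (α) and leave the hydroxyl β.

Step 24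
Reactants: 30 7α-(3-methoxyprop-1-ynyl) 7β-carbinol
Product: 31 7α-propadienyl 7β-carbinol
Conditions: LiAlH4, Et2O, reflux
Reagents that add atoms: none
Why: Hydroxyl-directed trans-hydroalumination of the propargylic alcohol followed by 1,2-elimination of methoxide (SN2′ hydride reduction) gives the terminal allene without touching C7.

Step 25
Reactants: 31 7α-propadienyl 7β-carbinol
Product: 34 ten-membered 6α-chloro 7-ketone, via potassium alkoxide 32 (not isolated), via potassium dienolate 33 (not isolated)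
Conditions: KH, 18-crown-6, THF, 0 → 25 °C; then NCS, −78 °C; NH4Cl (aq)
Reagents that add atoms: N-chlorosuccinimide O=C1CCC(=O)N1Cl
Why: Proposed new method: KH/18-crown-6 turns 31 into the free alkoxide 32, in which the oxyanion weakens the C2–C7 bond and the equatorial vinyl (C2) and propadienyl (C7) groups stand gauche on the rigid trans-decalin, so a chair-like anionic oxy-Cope [3,3] shift (C4–C5 forms as C2–C7 breaks) is expected to give dienolate 33, which NCS chlorinates at C6; the closest known reaction type is the anionic oxy-Cope ring expansion of trans-1,2-dialkenylcyclohexanols to cyclodec-5-enones with in-flask trapping of the enolate, an allenyl partner on a diol monoether being untested. The ten-membered ring is not closed end to end but opened out of ring B by a four-atom ring expansion through the six-centre array C4=C3–C2–C7–C6=C5, in which C1 and C8 sit equatorial, hence trans ring bonds at the new C2=C3 enol ether (CIP Z) and at C6=C7. The allene reacts through its inner π bond, so C5 keeps the C16 methylene, at first orthogonal to the enolate, and this together with the usual α preference of dienolates directs chlorine to C6 and not to C16. C6 is the only new stereocentre and is fixed by the enolate face NCS can reach: the conformer delivered by the chair exposes the face anti to the broken C2–C7 bond, whereas the 6α-chloride needs the other face, which is outside only after the C6=C7 unit has turned with H-6 passing through the ring, the reason for ageing 33 at 25 °C before NCS is added at −78 °C. This facial selectivity is the least secure demand of the step; the others, [3,3] shift over C2–C7 fragmentation and survival of the allene under KH, rest on the pre-organised gauche π systems and on the methyl ether that keeps O2 out of enolate chemistry.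

Step 26
Reactants: 34 ten-membered 6α-chloro 7-ketone
Product: 35 7α-alcohol
Conditions: NaBH4, MeOH/CH2Cl2, −78 °C
Reagents that add atoms: none
Why: Borohydride reduction by peripheral attack on the conformer in which C5 and C9 lie on the inner side of the carbonyl plane and the C6–Cl and C8–O bonds eclipse C=O, so that hydride arrives on the side of H-6 and H-8 and the alcohol should be α (erythro to both neighbours).

Step 27
Reactants: 35 7α-alcohol; 36 2-bromopropanoyl bromide
Product: 37 7-O-(2-bromopropanoate)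
Conditions: pyridine, DMAP (cat.), CH2Cl2, −20 °C
Reagents that add atoms: none
Why: Acylation of the only free hydroxyl with an acyl bromide places the latent C17–C19 unit on O7 (the bromine-bearing carbon is a mixture of epimers and is planarised later).

Step 28
Reactants: 37 7-O-(2-bromopropanoate)
Product: 38 8α-hydroxy 2-ketone
Conditions: AcOH/THF/H2O (3:1:1), rt
Reagents that add atoms: water O
Why: Mild aqueous acid cleaves the triethylsilyl ether and hydrolyses the methyl enol ether (C3 protonation, loss of methanol) much faster than it attacks the dioxolane acetonide or the PMB ethers.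

Step 29
Reactants: 38 8α-hydroxy 2-ketone
Product: 39 2,8-diketone
Conditions: Dess–Martin periodinane, NaHCO3, CH2Cl2, 0 °C
Reagents that add atoms: none
Why: Dess–Martin oxidation of the only free hydroxyl under buffered, non-basic conditions that leave the now acidic H-7 in place.

Step 30
Reactants: 39 2,8-diketone
Product: 40 8α-hydroxy γ-lactone
Conditions: SmI2 (2.2 equiv), THF, −78 °C
Reagents that add atoms: none
Why: Intramolecular Reformatsky reaction: SmI2 reduces the C–Br bond and the samarium enolate adds to the neighbouring C8 ketone (5-exo closure forming C8–C17) without any base; C17 must arrive syn to O7 while the ring keeps C6 and C9 anticlinal and not eclipsed, which gives the trans-fused lactone with 8α-OH and the C17 methyl trans to C9, the epimer also favoured on equilibration.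

Step 31
Reactants: 40 8α-hydroxy γ-lactone
Product: 41 13α,14α-diol
Conditions: AcOH/H2O (4:1), 40 °C
Reagents that add atoms: none
Why: Acid hydrolysis of the isopropylidene acetal; PMB ethers, lactone and allylic chloride tolerate warm aqueous acetic acid.

Step 32
Reactants: 41 13α,14α-diol; 42 4-methylpentanoyl chloride
Product: 43 13-O-(4-methylpentanoate)
Conditions: 2,4,6-collidine, CH2Cl2, −40 → 0 °C
Reagents that add atoms: none
Why: Selective acylation of the equatorial C13 hydroxyl, the C14 hydroxyl being axial and neopentyl and the C8 hydroxyl tertiary.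

Step 33
Reactants: 43 13-O-(4-methylpentanoate)
Product: 44 2β-alcohol
Conditions: NaBH4, CeCl3·7H2O, MeOH, −40 °C
Reagents that add atoms: none
Why: Borohydride reduction of the C2 ketone from the face opposite the C15 methyl (hydride on the side of H-10) should give the 2β-alcohol, with esters and lactone inert under these conditions.

Step 34
Reactants: 44 2β-alcohol
Product: 45 2β,8α,9β,12α,14α-pentaol
Conditions: DDQ, CH2Cl2/pH 7 buffer, 0 °C
Reagents that add atoms: none
Why: Oxidative cleavage of both 4-methoxybenzyl ethers by DDQ in wet solvent frees O9 and O12 under neutral conditions, which keeps the C13 ester in place.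

Step 35
Reactants: 45 2β,8α,9β,12α,14α-pentaol
Product: 46 11α,20-epoxide
Conditions: VO(acac)2 (cat.), t-BuOOH (1.1 equiv), CH2Cl2, 0 °C
Reagents that add atoms: tert-butyl hydroperoxide CC(C)(C)OO
Why: Hydroxyl-directed epoxidation in which the allylic C12 hydroxyl (α) delivers oxygen to the α face of C11=C20, the face also open sterically (anti to the C15 methyl); the C5(16) methylene has no allylic hydroxyl and is deactivated by the allylic chlorine.

Step 36
Reactants: 46 11α,20-epoxide
Product: 47 CNP0196150.1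
Conditions: Ac2O, pyridine, DMAP (cat.), rt
Reagents that add atoms: acetic anhydride CC(=O)OC(C)=O
Why: Acetylation of the four secondary hydroxyls (O2, O9, O12, O14), with the tertiary C8 hydroxyl too hindered to react.

**Compound list**

1 | (S)-8a-methyl-3,4,8,8a-tetrahydronaphthalene-1,6(2H,7H)-dione (C2 and C12 carbonyls, C10=C11) | O=C1[C@@]2(C)CCC(=O)C=C2CCC1 | starting material
2 | (4aS,5S)-5-hydroxy-4a-methyl-4,4a,5,6,7,8-hexahydronaphthalen-2(3H)-one (2β-hydroxy enone) | O[C@@H]1[C@@]2(C)CCC(=O)C=C2CCC1 | intermediate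
3 | 2β-TBS ether of 2 | CC(C)(C)[Si](C)(C)O[C@@H]1[C@@]2(C)CCC(=O)C=C2CCC1 | intermediate
4 | trans-decalin-12-one, 2β-OTBS, H-10 α | CC(C)(C)[Si](C)(C)O[C@@H]1[C@@]2(C)CCC(=O)C[C@@H]2CCC1 | intermediate
5 | 13-en-12-one | CC(C)(C)[Si](C)(C)O[C@@H]1[C@@]2(C)C=CC(=O)C[C@@H]2CCC1 | intermediate
6 | 13α,14α-dihydroxy 12-ketone | CC(C)(C)[Si](C)(C)O[C@@H]1[C@@]2(C)[C@@H](O)[C@@H](O)C(=O)C[C@@H]2CCC1 | intermediate
7 | 13α,14α-O-isopropylidene 12-ketone | CC(C)(C)[Si](C)(C)O[C@@H]1[C@@]2(C)[C@@H](OC(C)(C)O4)[C@@H]4C(=O)C[C@@H]2CCC1 | intermediate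
8 | 11α-(dimethylaminomethyl) 12-ketone (Mannich base) | CC(C)(C)[Si](C)(C)O[C@@H]1[C@@]2(C)[C@@H](OC(C)(C)O4)[C@@H]4C(=O)[C@@H](CN(C)C)[C@@H]2CCC1 | intermediate
9 | 11α-(trimethylammoniomethyl) 12-ketone iodide | CC(C)(C)[Si](C)(C)O[C@@H]1[C@@]2(C)[C@@H](OC(C)(C)O4)[C@@H]4C(=O)[C@@H](C[N+](C)(C)C)[C@@H]2CCC1.[I-] | intermediate
10 | 11(20)-methylene 12-ketone | CC(C)(C)[Si](C)(C)O[C@@H]1[C@@]2(C)[C@@H](OC(C)(C)O4)[C@@H]4C(=O)C(=C)[C@@H]2CCC1 | intermediate
11 | 12α-alcohol, 11(20)-methylene | CC(C)(C)[Si](C)(C)O[C@@H]1[C@@]2(C)[C@@H](OC(C)(C)O4)[C@@H]4[C@@H](O)C(=C)[C@@H]2CCC1 | intermediate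
12 | 12α-PMB ether | CC(C)(C)[Si](C)(C)O[C@@H]1[C@@]2(C)[C@@H](OC(C)(C)O4)[C@@H]4[C@@H](OCc5ccc(OC)cc5)C(=C)[C@@H]2CCC1 | intermediate
13 | 2β-alcohol | O[C@@H]1[C@@]2(C)[C@@H](OC(C)(C)O4)[C@@H]4[C@@H](OCc5ccc(OC)cc5)C(=C)[C@@H]2CCC1 | intermediate
14 | 2-ketone | O=C1[C@@]2(C)[C@@H](OC(C)(C)O4)[C@@H]4[C@@H](OCc5ccc(OC)cc5)C(=C)[C@@H]2CCC1 | intermediate
15 | 7-en-2-one | O=C1[C@@]2(C)[C@@H](OC(C)(C)O4)[C@@H]4[C@@H](OCc5ccc(OC)cc5)C(=C)[C@@H]2CC=C1 | intermediate
16 | 2-triflyloxy-2(7),8-diene | O=S(=O)(OC=1[C@@]2(C)[C@@H](OC(C)(C)O4)[C@@H]4[C@@H](OCc5ccc(OC)cc5)C(=C)[C@@H]2C=CC=1)C(F)(F)F | intermediate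
17 | tributyl(vinyl)stannane | C=C[Sn](CCCC)(CCCC)CCCC | starting material
18 | 2-vinyl-2(7),8-diene (C4=C3–C2=C7–C8=C9 triene) | C=CC=1[C@@]2(C)[C@@H](OC(C)(C)O4)[C@@H]4[C@@H](OCc5ccc(OC)cc5)C(=C)[C@@H]2C=CC=1 | intermediate
19 | 2α,9α-epidioxy-2β-vinyl-7-ene (endoperoxide) | C=C[C@]1(OO6)[C@@]2(C)[C@@H](OC(C)(C)O4)[C@@H]4[C@@H](OCc5ccc(OC)cc5)C(=C)[C@@H]2[C@@H]6C=C1 | intermediate
20 | 2α-hydroxy-2β-vinyl-7-en-9-one | C=C[C@]1(O)[C@@]2(C)[C@@H](OC(C)(C)O4)[C@@H]4[C@@H](OCc5ccc(OC)cc5)C(=C)[C@@H]2C(=O)C=C1 | intermediate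
21 | 2α-methoxy-2β-vinyl-7-en-9-one | C=C[C@]1(OC)[C@@]2(C)[C@@H](OC(C)(C)O4)[C@@H]4[C@@H](OCc5ccc(OC)cc5)C(=C)[C@@H]2C(=O)C=C1 | intermediate
22 | 9β-hydroxy-2α-methoxy-2β-vinyl-7-ene | C=C[C@]1(OC)[C@@]2(C)[C@@H](OC(C)(C)O4)[C@@H]4[C@@H](OCc5ccc(OC)cc5)C(=C)[C@@H]2[C@H](O)C=C1 | intermediate
23 | 7β,8β-epoxy 9β-alcohol | C=C[C@]1(OC)[C@@]2(C)[C@@H](OC(C)(C)O4)[C@@H]4[C@@H](OCc5ccc(OC)cc5)C(=C)[C@@H]2[C@H](O)[C@H](O7)[C@H]71 | intermediate
24 | 7β,8β-epoxy 9β-PMB ether | C=C[C@]1(OC)[C@@]2(C)[C@@H](OC(C)(C)O4)[C@@H]4[C@@H](OCc5ccc(OC)cc5)C(=C)[C@@H]2[C@H](OCc8ccc(OC)cc8)[C@H](O7)[C@H]71 | intermediate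
25 | 7β,8α-diol | C=C[C@]1(OC)[C@@]2(C)[C@@H](OC(C)(C)O4)[C@@H]4[C@@H](OCc5ccc(OC)cc5)C(=C)[C@@H]2[C@H](OCc8ccc(OC)cc8)[C@@H](O)[C@@H]1O | intermediate
26 | 8α-TES ether 7β-alcohol | C=C[C@]1(OC)[C@@]2(C)[C@@H](OC(C)(C)O4)[C@@H]4[C@@H](OCc5ccc(OC)cc5)C(=C)[C@@H]2[C@H](OCc8ccc(OC)cc8)[C@@H](O[Si](CC)(CC)CC)[C@@H]1O | intermediate
27 | 7-ketone (8α-OTES, 9β-OPMB, 2α-OMe, 2β-vinyl) | C=C[C@]1(OC)[C@@]2(C)[C@@H](OC(C)(C)O4)[C@@H]4[C@@H](OCc5ccc(OC)cc5)C(=C)[C@@H]2[C@H](OCc8ccc(OC)cc8)[C@@H](O[Si](CC)(CC)CC)C1=O | intermediate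
28 | methyl propargyl ether (3-methoxyprop-1-yne) | COCC#C | starting material
29 | lithium 3-methoxyprop-1-yn-1-ide (LiC≡CCH2OMe) | [Li]C#CCOC | intermediate
30 | 7α-(3-methoxyprop-1-ynyl) 7β-carbinol | C=C[C@]1(OC)[C@@]2(C)[C@@H](OC(C)(C)O4)[C@@H]4[C@@H](OCc5ccc(OC)cc5)C(=C)[C@@H]2[C@H](OCc8ccc(OC)cc8)[C@@H](O[Si](CC)(CC)CC)[C@@]1(O)C#CCOC | intermediate
31 | 7α-propadienyl 7β-carbinol: trans-decalin with 2β-vinyl/2α-OMe and 7α-allenyl/7β-OH (both alkenyl groups equatorial) | C=C[C@]1(OC)[C@@]2(C)[C@@H](OC(C)(C)O4)[C@@H]4[C@@H](OCc5ccc(OC)cc5)C(=C)[C@@H]2[C@H](OCc8ccc(OC)cc8)[C@@H](O[Si](CC)(CC)CC)[C@@]1(O)C=C=C | intermediate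
32 | potassium 7β-alkoxide of 31 | C=C[C@]1(OC)[C@@]2(C)[C@@H](OC(C)(C)O4)[C@@H]4[C@@H](OCc5ccc(OC)cc5)C(=C)[C@@H]2[C@H](OCc8ccc(OC)cc8)[C@@H](O[Si](CC)(CC)CC)[C@@]1([O-])C=C=C.[K+] | intermediate
33 | potassium dienolate O–C7=C6–C5=C16 of the ten-membered ring (trans ring bonds at C2=C3 and C6=C7) | C=C1C/C=C(\OC)/[C@@]2(C)[C@@H](OC(C)(C)O4)[C@@H]4[C@@H](OCc5ccc(OC)cc5)C(=C)[C@@H]2[C@H](OCc8ccc(OC)cc8)[C@@H](O[Si](CC)(CC)CC)/C([O-])=C/1.[K+] | intermediate
34 | ten-membered 6α-chloro 7-ketone with C2 methyl enol ether (trans ring bonds, CIP Z), C5(16) methylene, 8α-OTES, 9β-OPMB | C=C1C/C=C(\OC)/[C@@]2(C)[C@@H](OC(C)(C)O4)[C@@H]4[C@@H](OCc5ccc(OC)cc5)C(=C)[C@@H]2[C@H](OCc8ccc(OC)cc8)[C@@H](O[Si](CC)(CC)CC)C(=O)[C@H]1Cl | intermediate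
35 | 6α-chloro 7α-alcohol | C=C1C/C=C(\OC)/[C@@]2(C)[C@@H](OC(C)(C)O4)[C@@H]4[C@@H](OCc5ccc(OC)cc5)C(=C)[C@@H]2[C@H](OCc8ccc(OC)cc8)[C@@H](O[Si](CC)(CC)CC)[C@@H](O)[C@H]1Cl | intermediate
36 | 2-bromopropanoyl bromide (racemic) | CC(Br)C(Br)=O | starting material
37 | 7-O-(2-bromopropanoate), epimers at the CHBr carbon | C=C1C/C=C(\OC)/[C@@]2(C)[C@@H](OC(C)(C)O4)[C@@H]4[C@@H](OCc5ccc(OC)cc5)C(=C)[C@@H]2[C@H](OCc8ccc(OC)cc8)[C@@H](O[Si](CC)(CC)CC)[C@@H](OC(=O)C(C)Br)[C@H]1Cl | intermediate
38 | 8α-hydroxy 2-ketone 7-O-(2-bromopropanoate) | C=C1CCC(=O)[C@@]2(C)[C@@H](OC(C)(C)O4)[C@@H]4[C@@H](OCc5ccc(OC)cc5)C(=C)[C@@H]2[C@H](OCc8ccc(OC)cc8)[C@@H](O)[C@@H](OC(=O)C(C)Br)[C@H]1Cl | intermediate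
39 | 2,8-diketone 7-O-(2-bromopropanoate) | C=C1CCC(=O)[C@@]2(C)[C@@H](OC(C)(C)O4)[C@@H]4[C@@H](OCc5ccc(OC)cc5)C(=C)[C@@H]2[C@H](OCc8ccc(OC)cc8)C(=O)[C@@H](OC(=O)C(C)Br)[C@H]1Cl | intermediate
40 | 8α-hydroxy-17-methyl γ-lactone (C7–O–C19(=O)–C17–C8, trans-fused), 2-ketone | C=C1CCC(=O)[C@@]2(C)[C@@H](OC(C)(C)O4)[C@@H]4[C@@H](OCc5ccc(OC)cc5)C(=C)[C@@H]2[C@H](OCc8ccc(OC)cc8)[C@]6(O)[C@@H](C)C(=O)O[C@H]6[C@H]1Cl | intermediate
41 | 13α,14α-diol lactone | C=C1CCC(=O)[C@@]2(C)[C@@H](O)[C@@H](O)[C@@H](OCc5ccc(OC)cc5)C(=C)[C@@H]2[C@H](OCc8ccc(OC)cc8)[C@]6(O)[C@@H](C)C(=O)O[C@H]6[C@H]1Cl | intermediate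
42 | 4-methylpentanoyl chloride | CC(C)CCC(Cl)=O | starting material
43 | 13α-O-(4-methylpentanoate) 14α-alcohol | C=C1CCC(=O)[C@@]2(C)[C@@H](O)[C@@H](OC(=O)CCC(C)C)[C@@H](OCc5ccc(OC)cc5)C(=C)[C@@H]2[C@H](OCc8ccc(OC)cc8)[C@]6(O)[C@@H](C)C(=O)O[C@H]6[C@H]1Cl | intermediate
44 | 2β-alcohol | C=C1CC[C@H](O)[C@@]2(C)[C@@H](O)[C@@H](OC(=O)CCC(C)C)[C@@H](OCc5ccc(OC)cc5)C(=C)[C@@H]2[C@H](OCc8ccc(OC)cc8)[C@]6(O)[C@@H](C)C(=O)O[C@H]6[C@H]1Cl | intermediate
45 | 2β,8α,9β,12α,14α-pentaol 13-ester | C=C1CC[C@H](O)[C@@]2(C)[C@@H](O)[C@@H](OC(=O)CCC(C)C)[C@@H](O)C(=C)[C@@H]2[C@H](O)[C@]6(O)[C@@H](C)C(=O)O[C@H]6[C@H]1Cl | intermediate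
46 | 11α,20-epoxide of 45 | C=C1CC[C@H](O)[C@@]2(C)[C@@H](O)[C@@H](OC(=O)CCC(C)C)[C@@H](O)[C@]3(CO3)[C@@H]2[C@H](O)[C@]6(O)[C@@H](C)C(=O)O[C@H]6[C@H]1Cl | intermediate
47 | CNP0196150.1: 2β,9β,12α,14α-tetraacetoxy-6α-chloro-11α,20-epoxy-8α-hydroxy-13α-(4-methylpentanoyloxy)briar-5(16)-en-19,7-olide | C=C1CC[C@H](OC(C)=O)[C@@]2(C)[C@@H](OC(C)=O)[C@@H](OC(=O)CCC(C)C)[C@@H](OC(C)=O)[C@]3(CO3)[C@@H]2[C@H](OC(C)=O)[C@]2(O)[C@@H](C)C(=O)O[C@H]2[C@H]1Cl | target

**Step count and risks**

Total step count: 36. Longest linear sequence: 36 steps (from 1; 17, 28, 36 and 42 are bought).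

Steps most likely to fail:

1. Step 25 (bears the label). Three things may go wrong: heterolysis of the C2–C7 bond of the alkoxide (fragmentation or a [1,3] shift through an α-methoxyallyl anion), base-induced isomerisation of the allene before it engages, or chlorination of the dienolate on the wrong face of C6. The fallback uses known chemistry only, from 27 back to 34. Ketone 27 is treated with (E)-3-(dimethylamino)prop-1-enyllithium and CeCl3 (from the alkenyl bromide and t-BuLi) to give the 7α-[(E)-3-(dimethylamino)prop-1-enyl] 7β-carbinol F1. The classical anionic oxy-Cope ring expansion of this trans-1,2-dialkenylcyclohexanol (KH, 18-crown-6, THF; NH4Cl) gives the ten-membered 7-ketone with a dimethylaminomethyl group on C5 F2. Aqueous H2O2 in methanol forms the amine N-oxide F3, which on warming undergoes Cope elimination (H-5 is the only β-hydrogen) to the 5(16)-methylene 7-ketone F4. Kinetic deprotonation at C6 (LiN(iPr)2, −78 °C) and chlorination of the lithium dienolate with NCS return to 34. The C–Cl bond is then made on an isolated ketone, so C6 epimers can be separated or equilibrated before the material is carried on.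

2. Step 26. Hydride may be delivered to the wrong face of the ten-membered ketone if the ring does not adopt the assumed conformer, or the chlorohydrin alkoxide may close to an epoxide. The fallback runs from 34 back to 37. If the 7β-alcohol F5 forms, it is esterified with inversion at C7 by Mitsunobu reaction with 2-bromopropanoic acid (PPh3, diisopropyl azodicarboxylate, toluene, 0 °C), which gives 37 directly.

3. Step 30. Electron transfer to the α-acyloxy ketone (loss of the O7 ester by C7–O cleavage) or to the allylic chloride may compete with reduction of the C–Br bond, or the samarium enolate may add to the other face of C8. The fallback runs from 35 back to 40 and makes the enolate by deprotonation. Alcohol 35 is acylated with propanoyl chloride to the 7-O-propanoate F6, aqueous acetic acid unmasks the 8α-hydroxy 2-ketone F7, and Dess–Martin oxidation gives the 8-keto propanoate F8. LiN(SiMe3)2 (THF, −78 °C) then closes the lactone by intramolecular aldol addition to give 40, the low temperature favouring ester enolisation over removal of H-7.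

Further compounds
F1 | step 25 | 7α-[(E)-3-(dimethylamino)prop-1-enyl] 7β-carbinol | C=C[C@]1(OC)[C@@]2(C)[C@@H](OC(C)(C)O4)[C@@H]4[C@@H](OCc5ccc(OC)cc5)C(=C)[C@@H]2[C@H](OCc8ccc(OC)cc8)[C@@H](O[Si](CC)(CC)CC)[C@@]1(O)/C=C/CN(C)C
F2 | step 25 | ten-membered 7-ketone with 5-(dimethylaminomethyl) group and C2 methyl enol ether | CN(C)C[C@H]1C/C=C(\OC)/[C@@]2(C)[C@@H](OC(C)(C)O4)[C@@H]4[C@@H](OCc5ccc(OC)cc5)C(=C)[C@@H]2[C@H](OCc8ccc(OC)cc8)[C@@H](O[Si](CC)(CC)CC)C(=O)C1
F3 | step 25 | amine N-oxide of F2 | C[N+](C)([O-])C[C@H]1C/C=C(\OC)/[C@@]2(C)[C@@H](OC(C)(C)O4)[C@@H]4[C@@H](OCc5ccc(OC)cc5)C(=C)[C@@H]2[C@H](OCc8ccc(OC)cc8)[C@@H](O[Si](CC)(CC)CC)C(=O)C1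
F4 | step 25 | 5(16)-methylene 7-ketone (34 without chlorine) | C=C1C/C=C(\OC)/[C@@]2(C)[C@@H](OC(C)(C)O4)[C@@H]4[C@@H](OCc5ccc(OC)cc5)C(=C)[C@@H]2[C@H](OCc8ccc(OC)cc8)[C@@H](O[Si](CC)(CC)CC)C(=O)C1
F5 | step 26 | 6α-chloro 7β-alcohol (7-epimer of 35) | C=C1C/C=C(\OC)/[C@@]2(C)[C@@H](OC(C)(C)O4)[C@@H]4[C@@H](OCc5ccc(OC)cc5)C(=C)[C@@H]2[C@H](OCc8ccc(OC)cc8)[C@@H](O[Si](CC)(CC)CC)[C@H](O)[C@H]1Cl
F6 | step 30 | 7-O-propanoate of 35 | C=C1C/C=C(\OC)/[C@@]2(C)[C@@H](OC(C)(C)O4)[C@@H]4[C@@H](OCc5ccc(OC)cc5)C(=C)[C@@H]2[C@H](OCc8ccc(OC)cc8)[C@@H](O[Si](CC)(CC)CC)[C@@H](OC(=O)CC)[C@H]1Cl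
F7 | step 30 | 8α-hydroxy 2-ketone 7-O-propanoate | C=C1CCC(=O)[C@@]2(C)[C@@H](OC(C)(C)O4)[C@@H]4[C@@H](OCc5ccc(OC)cc5)C(=C)[C@@H]2[C@H](OCc8ccc(OC)cc8)[C@@H](O)[C@@H](OC(=O)CC)[C@H]1Cl
F8 | step 30 | 2,8-diketone 7-O-propanoate | C=C1CCC(=O)[C@@]2(C)[C@@H](OC(C)(C)O4)[C@@H]4[C@@H](OCc5ccc(OC)cc5)C(=C)[C@@H]2[C@H](OCc8ccc(OC)cc8)C(=O)[C@@H](OC(=O)CC)[C@H]1Cl
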